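Ring A is grown from dimethyl squarate instead of being taken from an arene. The C7 and C8 methoxy groups and the C8a oxygen are the enol ether/carbonyl array of the squarate, so C6, C7, C8 and C8a come from a cyclobutenone, and C5 and C4a from a β‑benzyloxyacrylate whose ester carbon becomes C4. Heating the 4‑alkenyl‑2,3‑dimethoxycyclobutenone opens it to a dienylketene that forms the C8a–C4a bond and aromatises. One operation thus gives a salicylate with four differentiated ring A oxygens (free C8a–OH, benzyl at C5). Ring C follows by Claisen condensation with a ring B methoxymethyl ketone, acid closure and hydrogenolysis.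

Key step: step 6

Remark: every sp3 stereocentre that arises on the way (in the cyclobutenones and in the diketone) is racemic and is erased by aromatisation, and the target is achiral; only alkene geometry has to be controlled.

Step 1
Reactants: 1 dimethyl squarate
Product: 2 4-hydroxy-2,3-dimethoxycyclobut-2-en-1-one (racemic)
Conditions: LiAlH(Ot-Bu)3 (1.05 equiv), THF, −78 to −20 °C
Reagents that add atoms: none
Why: Chemoselective 1,2-reduction of one of the two equivalent carbonyl groups by a bulky, mild hydride, whose aluminium alkoxide resists a second reduction at low temperature and gives the racemic carbinol whose stereocentre is erased in step 6.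

Step 2
Reactants: 2 4-hydroxy-2,3-dimethoxycyclobut-2-en-1-one
Product: 4 4-chloro-2,3-dimethoxycyclobut-2-en-1-one (racemic), via mesylate 3 (not isolated)
Conditions: MsCl (1.1 equiv), Et3N (1.2 equiv), CH2Cl2, −20 to 0 °C; used crude
Reagents that add atoms: methanesulfonyl chloride, CS(=O)(=O)Cl (supplies the chlorine)
Why: Sulfonylation followed by chloride substitution of an oxygen-stabilised allylic alcohol, in which chloride should return to the carbon that restores the conjugated vinylogous ester, while buffered anhydrous conditions avoid the acid-mediated loss of methanol to the semisquarate (racemic centre, erased in step 6).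

Step 3
Reactants: 5 methyl propiolate; 6 benzyl alcohol
Product: 7 methyl (E)-3-(benzyloxy)prop-2-enoate
Conditions: DABCO (10 mol%), CH2Cl2, 0 °C to rt
Reagents that add atoms: none
Why: Amine-catalysed oxa-Michael addition of an alcohol to a propiolate, which should give the thermodynamically preferred (E)-β-alkoxyacrylate.

Step 4
Reactants: 7 methyl (E)-3-(benzyloxy)prop-2-enoate
Product: 9 methyl (Z)-3-(benzyloxy)-3-(tributylstannyl)prop-2-enoate (tin cis to the ester), via vinyllithium 8 (not isolated)
Conditions: LiN(i-Pr)2 (1.1 equiv), THF, −95 °C; Bu3SnCl, −95 to −78 °C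
Reagents that add atoms: tributyltin chloride, CCCC[Sn](Cl)(CCCC)CCCC
Why: Directed β-lithiation of a β-alkoxyacrylate, in which the vinylic hydrogen cis to the ester is acidified by the attached oxygen and the lithium is held by carbonyl chelation, so that the configurationally stable vinyllithium should be stannylated with retention.

Step 5
Reactants: 4 4-chloro-2,3-dimethoxycyclobut-2-en-1-one; 9 methyl (Z)-3-(benzyloxy)-3-(tributylstannyl)prop-2-enoate
Product: 10 methyl (E)-3-(benzyloxy)-3-(2,3-dimethoxy-4-oxocyclobut-2-en-1-yl)prop-2-enoate (racemic; cyclobutenyl cis to the ester)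
Conditions: PdCl2(PhCN)2 (5 mol%), P(2-furyl)3 (10 mol%), 1,4-dioxane, 45 °C; short cold silica filtration, used at once
Reagents that add atoms: none
Why: Stille cross-coupling of a 4-chlorocyclobutenone, an activated allylic-type chloride that should add readily to zerovalent palladium formed in situ, with transfer of the α-alkoxyalkenyl group from tin with retention of geometry and formation of the C6–C5 bond at the chlorine-bearing carbon (racemic centre, erased in step 6).

Step 6
Reactants: 10 methyl (E)-3-(benzyloxy)-3-(2,3-dimethoxy-4-oxocyclobut-2-en-1-yl)prop-2-enoate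
Product: 13 methyl 6-(benzyloxy)-2-hydroxy-3,4-dimethoxybenzoate, via dienylketene 11 (not isolated), via cyclohexadienone 12 (not isolated)
Conditions: PhMe (0.01 M, slow addition of 10), 100 °C, argon
Reagents that add atoms: none
Why: Thermal four-electron conrotatory opening of 10 cleaves the bond between the carbonyl carbon and the sp3 carbon and gives dienylketene 11, whose ketene carbon (C8a) is joined to the acrylate α-carbon (C4a) by a six-electron disrotatory electrocyclisation, and enolisation of cyclohexadienone 12 then gives the phenol. The closest known reaction type is the thermal ring expansion of 4-alkenylcyclobutenones to phenols, the closing stage of the Danheiser benzannulation and of squarate-based phenol syntheses. Ring A is closed by this 6π electrocyclisation, which forms the C8a–C4a bond and no other skeletal bond. No stereocentre survives, since the sp3 centres of 10 and 12 vanish on opening and on aromatisation. The step needs ring closure to outrun bimolecular capture of the ketene (dimerisation, acylation of the phenol already formed); because the opening is reversible, the isomer with the alkenyl group turned outward should revert to 10 while only the cis isomer 11 is drained, and high dilution in an aprotic solvent keeps bimolecular paths slow. The ester that points inward at C4a should be tolerated because the ketene carbon it approaches is sp-hybridised and bears no substituent.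

Step 7
Reactants: 14 3-bromobenzene-1,2-diol (3-bromocatechol)
Product: 15 1,2-bis(benzyloxy)-3-bromobenzene
Conditions: BnBr (2.3 equiv), K2CO3, DMF, 60 °C
Reagents that add atoms: benzyl bromide, BrCc1ccccc1
Why: Williamson ether synthesis, in which both catechol hydroxyls are alkylated by benzyl bromide under carbonate in a polar aprotic solvent.

Step 8
Reactants: 15 1,2-bis(benzyloxy)-3-bromobenzene; 16 N,2-dimethoxy-N-methylacetamide
Product: 19 1-[2,3-bis(benzyloxy)phenyl]-2-methoxyethan-1-one, via aryllithium 17 (not isolated), via lithium hemiaminal 18 (not isolated)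
Conditions: n-BuLi (1.05 equiv), THF, −78 °C; then 16, −78 to 0 °C
Reagents that add atoms: none
Why: Bromine–lithium exchange followed by Weinreb ketone synthesis, in which the aryllithium should add only once because the chelated tetrahedral adduct persists until aqueous work-up, and at −78 °C the ortho benzyl ether is not attacked.

Step 9
Reactants: 13 methyl 6-(benzyloxy)-2-hydroxy-3,4-dimethoxybenzoate; 19 1-[2,3-bis(benzyloxy)phenyl]-2-methoxyethan-1-one
Product: 21 1-[6-(benzyloxy)-2-hydroxy-3,4-dimethoxyphenyl]-3-[2,3-bis(benzyloxy)phenyl]-2-methoxypropane-1,3-dione (racemic; keto–enol mixture), via lithium enolate 20 (not isolated)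
Conditions: LiN(SiMe3)2 (3.5 equiv), THF, −78 to 40 °C
Reagents that add atoms: none
Why: Crossed Claisen condensation (acylation of a ketone enolate by a salicylate ester), in which the chelated enolate should add to the ester of the lithium phenoxide of 13, held coplanar with the ring and activated by lithium, and deprotonation of the resulting 1,3-diketone drives the equilibrium (the new stereocentre is racemic and is erased in step 10).

Step 10
Reactants: 21 1-[6-(benzyloxy)-2-hydroxy-3,4-dimethoxyphenyl]-3-[2,3-bis(benzyloxy)phenyl]-2-methoxypropane-1,3-dione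
Product: 22 5-(benzyloxy)-2-[2,3-bis(benzyloxy)phenyl]-3,7,8-trimethoxy-4H-chromen-4-one
Conditions: p-TsOH·H2O (0.2 equiv), PhMe, 90 °C, 4 Å MS
Reagents that add atoms: none
Why: Acid-catalysed cyclodehydration of a 2-hydroxyaryl 1,3-diketone to the chromone, in which the only free phenol (C8a–OH) adds to the ring B carbonyl and water is lost, so that ring C can close in one direction only while catalytic sulfonic acid in toluene should spare the benzyl ethers.

Step 11
Reactants: 22 5-(benzyloxy)-2-[2,3-bis(benzyloxy)phenyl]-3,7,8-trimethoxy-4H-chromen-4-one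
Product: 23 5,2',3'-trihydroxy-3,7,8-trimethoxyflavone
Conditions: H2 (1 atm), 10% Pd/C, EtOAc–MeOH, rt
Reagents that add atoms: none
Why: Catalytic hydrogenolysis of three aryl benzyl ethers over Pd/C, which should leave the tetrasubstituted C2–C3 double bond of the flavone and the methyl ethers untouched.

Compound list
1 | dimethyl squarate (3,4-dimethoxycyclobut-3-ene-1,2-dione) | COC1=C(OC)C(=O)C1=O | starting material
2 | 4-hydroxy-2,3-dimethoxycyclobut-2-en-1-one (racemic) | COC1=C(OC)C(=O)C1O | intermediate
3 | 2,3-dimethoxy-4-oxocyclobut-2-en-1-yl methanesulfonate (racemic, not isolated) | COC1=C(OC)C(=O)C1OS(C)(=O)=O | intermediate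
4 | 4-chloro-2,3-dimethoxycyclobut-2-en-1-one (racemic) | COC1=C(OC)C(=O)C1Cl | intermediate
5 | methyl propiolate | C#CC(=O)OC | starting material
6 | benzyl alcohol | OCc1ccccc1 | starting material
7 | methyl (E)-3-(benzyloxy)prop-2-enoate | COC(=O)/C=C/OCc1ccccc1 | intermediate
8 | methyl (E)-3-(benzyloxy)-3-lithioprop-2-enoate (lithium cis to the ester, not isolated) | COC(=O)/C=C(/OCc1ccccc1)[Li] | intermediate
9 | methyl (Z)-3-(benzyloxy)-3-(tributylstannyl)prop-2-enoate (tin cis to the ester) | COC(=O)/C=C(/OCc1ccccc1)[Sn](CCCC)(CCCC)CCCC | intermediate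
10 | methyl (E)-3-(benzyloxy)-3-(2,3-dimethoxy-4-oxocyclobut-2-en-1-yl)prop-2-enoate (racemic) | COC(=O)/C=C(/OCc1ccccc1)C1C(=O)C(OC)=C1OC | intermediate
11 | methyl (2E,4E)-3-(benzyloxy)-5,6-dimethoxy-7-oxohepta-2,4,6-trienoate (dienylketene, not isolated) | O=C=C(OC)/C(OC)=C\C(OCc1ccccc1)=C/C(=O)OC | intermediate
12 | methyl 6-(benzyloxy)-3,4-dimethoxy-2-oxocyclohexa-3,5-diene-1-carboxylate (racemic, not isolated) | COC(=O)C1C(=O)C(OC)=C(OC)C=C1OCc1ccccc1 | intermediate
13 | methyl 6-(benzyloxy)-2-hydroxy-3,4-dimethoxybenzoate | COC(=O)c1c(O)c(OC)c(OC)cc1OCc1ccccc1 | intermediate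
14 | 3-bromobenzene-1,2-diol | Oc1cccc(Br)c1O | starting material
15 | 1,2-bis(benzyloxy)-3-bromobenzene | Brc1cccc(OCc2ccccc2)c1OCc1ccccc1 | intermediate
16 | N,2-dimethoxy-N-methylacetamide | COCC(=O)N(C)OC | starting material
17 | [2,3-bis(benzyloxy)phenyl]lithium (not isolated) | [Li]c1cccc(OCc2ccccc2)c1OCc1ccccc1 | intermediate
18 | lithium 1-[2,3-bis(benzyloxy)phenyl]-2-methoxy-1-[methoxy(methyl)amino]ethan-1-olate (racemic, not isolated) | [Li]OC(COC)(N(C)OC)c1cccc(OCc2ccccc2)c1OCc1ccccc1 | intermediate
19 | 1-[2,3-bis(benzyloxy)phenyl]-2-methoxyethan-1-one | COCC(=O)c1cccc(OCc2ccccc2)c1OCc1ccccc1 | intermediate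
20 | lithium (Z)-1-[2,3-bis(benzyloxy)phenyl]-2-methoxyethen-1-olate (not isolated) | CO/C=C(\O[Li])c1cccc(OCc2ccccc2)c1OCc1ccccc1 | intermediate
21 | 1-[6-(benzyloxy)-2-hydroxy-3,4-dimethoxyphenyl]-3-[2,3-bis(benzyloxy)phenyl]-2-methoxypropane-1,3-dione (racemic) | COc1cc(OCc2ccccc2)c(C(=O)C(OC)C(=O)c2cccc(OCc3ccccc3)c2OCc2ccccc2)c(O)c1OC | intermediate
22 | 5-(benzyloxy)-2-[2,3-bis(benzyloxy)phenyl]-3,7,8-trimethoxy-4H-chromen-4-one | COc1cc(OCc2ccccc2)c2c(=O)c(OC)c(-c3cccc(OCc4ccccc4)c3OCc3ccccc3)oc2c1OC | intermediate
23 | 5,2',3'-trihydroxy-3,7,8-trimethoxyflavone | COc1cc(O)c2c(=O)c(OC)c(-c3cccc(O)c3O)oc2c1OC | target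

Total step count: 11. Longest linear sequence: 7 steps (1, 2, 5, 6, 9, 10, 11).

Steps most likely to fail

Step 6. The ketene may be consumed by bimolecular paths (dimerisation, acylation of the phenol as it forms), or the precursor may drift by proton shift from its doubly activated C–H before it opens, so that ring A is not closed. Fallback, setting out from bromide 15 and returning at target 23: ring A would be taken from an arene instead of being built. Purchased 1,2,3,5-tetramethoxybenzene would be acylated with methoxyacetyl chloride and AlCl3 in CH2Cl2, the buttressed ortho methyl ether being cleaved in the same operation, to give 1-(2-hydroxy-3,4,6-trimethoxyphenyl)-2-methoxyethan-1-one F1. Aryllithium 17 from 15 would be quenched with methyl chloroformate to give methyl 2,3-bis(benzyloxy)benzoate F2. Claisen condensation of the dianion of F1 (LiN(SiMe3)2, THF) with the unhindered ester F2 should give 1-[2,3-bis(benzyloxy)phenyl]-3-(2-hydroxy-3,4,6-trimethoxyphenyl)-2-methoxypropane-1,3-dione F3, and acid (p-TsOH, PhMe) should close it to 2-[2,3-bis(benzyloxy)phenyl]-3,5,7,8-tetramethoxy-4H-chromen-4-one F4. BCl3 in CH2Cl2 (−78 to 0 °C) should then remove both benzyl groups and, through chelation to the C4 carbonyl, the C5 methyl group alone, giving 23.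

Step 9. The enolate may fail to add to the flanked, phenoxide-deactivated ester carbonyl and be lost to self-condensation of the ketone. Fallback, setting out from salicylate 13 and bromide 15 and returning at diketone 21: the polarity of the condensation would be inverted in the Baker–Venkataraman sense, with ring A as the enolate and ring B as the acyl donor. Ester 13 would be converted with Me(MeO)NH·HCl and AlMe3 into 6-(benzyloxy)-2-hydroxy-N,3,4-trimethoxy-N-methylbenzamide F5, and methoxymethyllithium (from Bu3SnCH2OMe and n-BuLi) would turn this into 1-[6-(benzyloxy)-2-hydroxy-3,4-dimethoxyphenyl]-2-methoxyethan-1-one F6. Aryllithium 17 from 15 and CO2 would give 2,3-bis(benzyloxy)benzoic acid F7, and (COCl)2 with catalytic DMF would give 2,3-bis(benzyloxy)benzoyl chloride F8. The dianion of F6 (LiN(SiMe3)2, THF, −78 °C) would be acylated by F8, on carbon directly or on oxygen followed by base-induced acyl shift, to give 21.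

Step 5. Transfer of the hindered, chelated alkenyl group from tin to palladium may be slow, so that the chloride ionises or decomposes and the coupled product opens prematurely during prolonged warming. Fallback, setting out from acrylate 7 and chloride 4 and returning at 10: tin would be replaced by zinc. Vinyllithium 8 would be transmetalated with ZnCl2 at −95 °C to methyl (Z)-3-(benzyloxy)-3-(chlorozincio)prop-2-enoate F9 (not isolated) and coupled with 4 under zerovalent palladium catalysis (Pd(PPh3)4, THF, 0 °C to rt; Negishi coupling). The fast zinc-to-palladium transfer allows a temperature at which neither 4 nor 10 is at risk, and the isolation of stannane 9 is no longer needed.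

Further compounds
F1 | step 6 | 1-(2-hydroxy-3,4,6-trimethoxyphenyl)-2-methoxyethan-1-one | COCC(=O)c1c(O)c(OC)c(OC)cc1OC
F2 | step 6 | methyl 2,3-bis(benzyloxy)benzoate | COC(=O)c1cccc(OCc2ccccc2)c1OCc1ccccc1
F3 | step 6 | 1-[2,3-bis(benzyloxy)phenyl]-3-(2-hydroxy-3,4,6-trimethoxyphenyl)-2-methoxypropane-1,3-dione (racemic) | COc1cc(OC)c(C(=O)C(OC)C(=O)c2cccc(OCc3ccccc3)c2OCc2ccccc2)c(O)c1OC
F4 | step 6 | 2-[2,3-bis(benzyloxy)phenyl]-3,5,7,8-tetramethoxy-4H-chromen-4-one | COc1cc(OC)c2c(=O)c(OC)c(-c3cccc(OCc4ccccc4)c3OCc3ccccc3)oc2c1OC
F5 | step 9 | 6-(benzyloxy)-2-hydroxy-N,3,4-trimethoxy-N-methylbenzamide | CON(C)C(=O)c1c(O)c(OC)c(OC)cc1OCc1ccccc1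
F6 | step 9 | 1-[6-(benzyloxy)-2-hydroxy-3,4-dimethoxyphenyl]-2-methoxyethan-1-one | COCC(=O)c1c(O)c(OC)c(OC)cc1OCc1ccccc1
F7 | step 9 | 2,3-bis(benzyloxy)benzoic acid | OC(=O)c1cccc(OCc2ccccc2)c1OCc1ccccc1
F8 | step 9 | 2,3-bis(benzyloxy)benzoyl chloride | ClC(=O)c1cccc(OCc2ccccc2)c1OCc1ccccc1
F9 | step 5 | methyl (Z)-3-(benzyloxy)-3-(chlorozincio)prop-2-enoate (zinc cis to the ester) | COC(=O)/C=C(/OCc1ccccc1)[Zn]Cl
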